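## Structural features

The target is a 2,4-disubstituted 1,3-thiazole with two acyclic arms; the numbering used here is thiazole C2–C7(CH3)2–C8H(OH)–C9H2–C10H=C11H–C12(=C12′H2)–C13H2–C14H2–NHCO2CH3 for the eastern arm and thiazole C4–C15H2–C16H=C17H–C18H2–C19H=C20H2 for the western arm. The western arm is a skipped (E)-diene whose C15 (thiazolyl-allylic) and C18 (bis-allylic) methylenes allow the double bonds to slide into conjugation under strong base or metal hydride catalysis. In the eastern arm the quaternary C7 sits between the thiazole and the only stereocentre, the (R)-carbinol C8, which is therefore neopentylic and hindered but has no stereogenic neighbour. C8 is homoallylic to the (Z)-C10=C11 bond, which is conjugated with the 1,1-disubstituted C12=C12′ methylene; C12 also carries the C13–C14 chain that ends in a secondary methyl carbamate. The (Z)-diene is the most fragile part (E/Z isomerisation by acid, radicals or metal hydrides), followed by the skipped diene, and the thiazole is a potential ligand for late transition metals. The real difficulty is the C8–C12 segment: a geometrically pure (Z)-diene two atoms away from a free, enantiopure carbinol, in a molecule that has no ring to hold that geometry. The key step exploits the fact that O8 and C11 are 1,4-related and cis across C10=C11, so that O8–C8–C9–C10=C11 is the opened form of a 2,3-dihydrofuran whose vinylic C11–O bond can be exchanged for the C11–C12 bond with retention, while the C12′–C12–C13 triad is the retron of a 2-metallated allylsilane. In one sentence, the route is a nickel-catalysed C(sp2)–O ring-opening cross-coupling of an enantiopure 2-substituted 2,3-dihydrofuran with a 2-magnesiated allylsilane.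

## Logic of the disconnections

24 ⇒ 17 + 20. The C13–C14 bond is cut. The C12′=C12–C13 unit of 24 is the product pattern of an SE2′ reaction of an allylsilane, and the electrophile is then a one-carbon N-acyliminium ion that already carries the methyl carbamate. The gain is that the nitrogen arm arrives in its final form, with no N-protecting group and no N–H in any earlier intermediate. The forward step demands that the allylsilane outcompetes every other π-system and that silicon is lost before the cation can scramble the Z geometry; O8 is masked and released in the same flask (21, 23).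

17 ⇒ 13 + 14 (key). The C11–C12 bond is cut and, in the retrosynthetic direction, O8 is joined to C11. A five-membered ring cannot contain an (E)-C10=C11 bond, so the Z geometry stops being a selectivity problem and becomes a structural certainty. The ring oxygen is also its own protecting group for C8–OH. The gain is large: 13 has one stereocentre, no alkene geometry to control and no free hydroxyl, and 14 is bought. The forward step must cleave the C(sp2)–O bond with retention and leave the C8–O bond, the thiazole C–S bonds and the skipped diene alone.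

13 ⇒ 12. The O8–C11 bond is cut, which is the retron of an endo-cycloisomerisation of a terminal homopropargylic alcohol through a metal vinylidene. 13 becomes an acyclic alkynol whose only stereochemical element is C8. The forward step needs a catalyst that is not sequestered by the thiazole, and the product is an acid-sensitive enol ether that must be handled on base-washed supports.

12 ⇒ 9 + 10. The C8–C9 bond is cut, as an enantioselective propargylation of an aldehyde by an allenylboron reagent. This is where C8 is set. 9 has no α-hydrogen, so it can neither enolise nor racemise. The demand is Re-face addition under catalyst control, next to a quaternary carbon and a basic heterocycle.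

9 ⇒ 7 ⇒ 6 + 2, and 2 ⇒ 1. After adjustment of the oxidation level (aldehyde from ester), the C15–C16 bond is cut as an sp3–sp2 cross-coupling. The E geometry of C16=C17 then comes from syn-hydroboration of the alkyne of 1, and the skipped diene never meets a base stronger than phosphate. The demand is a coupling without double-bond migration.

6 ⇒ 4 + 5, and 4 ⇒ 3. The S1–C5 and N3–C4 bonds of the thiazole are cut (Hantzsch). The quaternary C7 is bought with 3. Because 5 is symmetric the regiochemistry is unambiguous, and the spare CH2Cl lands on C4 as the handle for C15.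

20 ⇒ 18. The N–CH2 and CH2–O bonds of the N,O-acetal are cut back to 18, formaldehyde and methanol.

## Other disconnections considered

Alternative 1: The first disconnection that comes to mind cuts C11–C12 in the open chain: a Stille coupling of the silyl-protected (Z)-vinyl iodide A1 with the vinylstannane A2, followed by desilylation. A1 would be reached from 9 by an asymmetric aldol or allylation, O-silylation, adjustment to the C10 aldehyde and a kinetically controlled iodo-olefination. Its Z geometry is therefore a selectivity question with a separation attached, whereas in the chosen plan the ring dictates it. O8 must be protected and deprotected, A2 needs a regiocontrolled hydrostannation and stoichiometric tin, and the sequence from 9 is about two operations longer.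

Alternative 2: Cutting both C10=C11 and C12=C12′ leads to an ene–yne cross-metathesis of the homoallylic alcohol A3 with the alkynyl carbamate A4, on paper the most convergent union. In the intermolecular mode the new C10=C11 bond is formed through an acyclic metallacycle with no element that favours Z, and the C19=C20 vinyl group of the western arm is an equally good metathesis partner. An intramolecular rescue would tether O8 and N through the carbamate carbonyl, close the ten-membered cyclic carbamate A5 in the endo mode and open it with methoxide. That would fix the geometry, but it rests on a medium-ring closure whose endo/exo preference and strain cannot be argued with the same confidence as the opening of a five-membered ring.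

Alternative 3: Cutting C10=C11 as a carbonyl olefination gives a Wittig reaction between the ylide of the phosphonium salt A6 and the 2-substituted acrolein A7. A non-stabilised ylide should favour Z, but an oxygen substituent at the γ-position of the ylide is known to erode that preference, and A7 is a polymerisable Michael acceptor towards the ylide. A6 also needs a two-carbon extension from C8 that ends in a primary halide, which implies hydroboration or oxidative cleavage chemistry that cannot distinguish the C19=C20 vinyl group. The western arm would then have to be added late, at the cost of several steps.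

Key step: step 8

Assumption: (R)-TRIP is taken to direct the allenylboronate to the Re face of 9, as BINOL-phosphoric acids of this series do in the analogous allylborations; if the sense is the opposite, (S)-TRIP is used with no other change.

## Steps

Step 1
Reactants: 1 pent-1-en-4-yne
Product: 2 2-[(1E)-penta-1,4-dien-1-yl]-4,4,5,5-tetramethyl-1,3,2-dioxaborolane
Conditions: HBpin (1.05 equiv), Cp2Zr(H)Cl (5 mol%), Et3N (10 mol%), neat, 60 °C
Reagents that add atoms: pinacolborane, CC1(C)OBOC1(C)C
Why: Zirconium-catalysed syn-hydroboration of the terminal alkyne places boron on the terminal carbon and gives the (E)-alkenylboronate; the alkyne should react much faster than the monosubstituted alkene under these conditions.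

Step 2
Reactants: 3 ethyl 2-cyano-2-methylpropanoate
Product: 4 ethyl 3-amino-2,2-dimethyl-3-sulfanylidenepropanoate
Conditions: (NH4)2S (20% aq., 1.5 equiv), MeOH, rt to 40 °C
Reagents that add atoms: ammonium sulfide, [NH4+].[NH4+].[S-2]
Why: Thiolysis of a nitrile: hydrosulfide adds to the ester-activated C≡N to give the primary thioamide, and the hindered α-quaternary ester should resist ammonolysis at this temperature.

Step 3
Reactants: 4 ethyl 3-amino-2,2-dimethyl-3-sulfanylidenepropanoate; 5 1,3-dichloropropan-2-one
Product: 6 ethyl 2-[4-(chloromethyl)-1,3-thiazol-2-yl]-2-methylpropanoate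
Conditions: EtOH, reflux; then aq. NaHCO3
Reagents that add atoms: none
Why: Hantzsch thiazole synthesis: S-alkylation by one CH2Cl of the symmetric dihaloketone, closure of N onto the carbonyl and dehydration; the second CH2Cl necessarily ends up on C4.

Step 4
Reactants: 6 ethyl 2-[4-(chloromethyl)-1,3-thiazol-2-yl]-2-methylpropanoate; 2 2-[(1E)-penta-1,4-dien-1-yl]-4,4,5,5-tetramethyl-1,3,2-dioxaborolane
Product: 7 ethyl 2-{4-[(2E)-hexa-2,5-dien-1-yl]-1,3-thiazol-2-yl}-2-methylpropanoate
Conditions: Pd(dppf)Cl2 (5 mol%), K3PO4 (3 equiv), THF/H2O 10:1, 60 °C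
Reagents that add atoms: none
Why: Suzuki–Miyaura sp3–sp2 coupling of a hetero-benzylic chloride with an (E)-alkenylboronate proceeds with retention of alkene geometry; the Pd–CH2-thiazolyl intermediate has no β-hydrogen and the phosphate base is too weak to move the skipped diene into conjugation.

Step 5
Reactants: 7 ethyl 2-{4-[(2E)-hexa-2,5-dien-1-yl]-1,3-thiazol-2-yl}-2-methylpropanoate
Product: 9 2-{4-[(2E)-hexa-2,5-dien-1-yl]-1,3-thiazol-2-yl}-2-methylpropanal, via aluminium hemiacetal 8 (not isolated)
Conditions: DIBAL-H (1.15 equiv), CH2Cl2, −78 °C; MeOH, then aq. Rochelle salt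
Reagents that add atoms: none
Why: Partial ester reduction: the neopentylic tetrahedral aluminium hemiacetal 8 should persist at −78 °C and collapse to the aldehyde only on work-up; 9 has no α-hydrogen and cannot enolise.

Step 6
Reactants: 9 2-{4-[(2E)-hexa-2,5-dien-1-yl]-1,3-thiazol-2-yl}-2-methylpropanal; 10 4,4,5,5-tetramethyl-2-(propa-1,2-dien-1-yl)-1,3,2-dioxaborolane
Product: 12 (3R)-2-{4-[(2E)-hexa-2,5-dien-1-yl]-1,3-thiazol-2-yl}-2-methylhex-5-yn-3-ol, via O-pinacolboryl ether 11 (not isolated)
Conditions: (R)-TRIP (10 mol%), 4 Å MS, toluene, −20 to 0 °C; aq. NaHCO3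
Reagents that add atoms: none
Why: Chiral phosphoric acid-catalysed propargylboration: the allenylboronate adds through a closed six-membered SE2′ transition state (γ-attack with allenyl-to-propargyl transposition) while the catalyst hydrogen-bonds a boronate oxygen and the formyl C–H and exposes the Re face, which sets C8 as R.

Step 7
Reactants: 12 (3R)-2-{4-[(2E)-hexa-2,5-dien-1-yl]-1,3-thiazol-2-yl}-2-methylhex-5-yn-3-ol
Product: 13 (2R)-2-(2-{4-[(2E)-hexa-2,5-dien-1-yl]-1,3-thiazol-2-yl}propan-2-yl)-2,3-dihydrofuran
Conditions: Mo(CO)6 (25 mol%), Me3NO (25 mol%), Et3N/Et2O 1:3, rt; Et3N-deactivated silica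
Reagents that add atoms: none
Why: Molybdenum-vinylidene cycloisomerisation of a terminal homopropargylic alcohol: a 1,2-hydrogen shift gives Mo=C=CH–, O8 adds to the electrophilic vinylidene carbon (net 5-endo closure) to give a cyclic oxacarbene, and an amine-mediated proton shift releases the endocyclic enol ether; C8 is not involved.

Step 8
Reactants: 13 (2R)-2-(2-{4-[(2E)-hexa-2,5-dien-1-yl]-1,3-thiazol-2-yl}propan-2-yl)-2,3-dihydrofuran; 14 (2-bromoprop-2-en-1-yl)trimethylsilane
Product: 17 (3R,5Z)-2-{4-[(2E)-hexa-2,5-dien-1-yl]-1,3-thiazol-2-yl}-2-methyl-7-[(trimethylsilyl)methyl]octa-5,7-dien-3-ol, via alkenyl Grignard reagent 15 (not isolated), via bromomagnesium alkoxide 16 (not isolated)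
Conditions: 14, Mg, THF, 40 °C; then 13, Ni(cod)2 (10 mol%), PCy3 (20 mol%), toluene/THF, 0 °C to rt; sat. aq. NH4Cl
Reagents that add atoms: none
Why: Kumada-type C–O cross-coupling of a cyclic enol ether with ring opening; the closest known reaction type is the nickel-catalysed opening of 2,3-dihydrofurans by aryl, methyl and silylmethyl Grignard reagents to (Z)-homoallylic alcohols. Ni(0), bound to the enol ether π-bond of 13 and assisted by magnesium on the ring oxygen, inserts into the vinylic C11–O bond to give a six-membered alkenylnickel alkoxide in which C9 and nickel are held cis on C10=C11. Transmetalation with 15 replaces the alkoxide on nickel by the 2-(silylmethyl)vinyl group and leaves O8 as the magnesium alkoxide 16; reductive elimination then forms C11–C12 with retention, so the new diene can only be Z. No ring is closed: the five-membered ring is opened and its oxygen becomes the free C8 hydroxyl on protonation. No stereocentre is formed and C8 is untouched, because its C(sp3)–O bond is neither allylic nor π-activated. The step needs C(sp2)–O insertion to win over insertion into the thiazole C–S bonds and over alkene migration in the C15–C20 arm; the enol ether is the only π-bond with a leaving oxygen that magnesium can activate, the thiazole nitrogen is flanked by the quaternary C7 and the C4 substituent, and 15 offers no easy β-hydride elimination (it would have to form an allene), so no nickel hydride should arise at this temperature.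

Step 9
Reactants: 18 methyl carbamate
Product: 20 methyl N-(methoxymethyl)carbamate, via methyl N-(hydroxymethyl)carbamate 19 (not isolated)
Conditions: (CH2O)n (1.05 equiv), K2CO3 (cat.), MeOH, 60 °C; then TsOH (cat.), MeOH, rt; distillation
Reagents that add atoms: formaldehyde (as paraformaldehyde), C=O; methanol, CO
Why: Base-catalysed N-hydroxymethylation of the carbamate followed by acid-catalysed exchange of OH for OMe through the N-acyliminium ion, the standard preparation of an N-acyliminium precursor.

Step 10
Reactants: 17 (3R,5Z)-2-{4-[(2E)-hexa-2,5-dien-1-yl]-1,3-thiazol-2-yl}-2-methyl-7-[(trimethylsilyl)methyl]octa-5,7-dien-3-ol; 20 methyl N-(methoxymethyl)carbamate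
Product: 24 methyl N-[(4Z,7R)-8-{4-[(2E)-hexa-2,5-dien-1-yl]-1,3-thiazol-2-yl}-7-hydroxy-8-methyl-3-methylidenenon-4-en-1-yl]carbamate, via O-trimethylsilyl ether 21 (not isolated), via N-acyliminium triflate 22 (not isolated), via O-trimethylsilyl ether 23 (not isolated)
Conditions: 2,6-di-tert-butyl-4-methylpyridine (1.5 equiv), TMSOTf (1.1 equiv), CH2Cl2, −78 °C; then 20 (1.2 equiv), TMSOTf (0.3 equiv), −78 to −40 °C; then K2CO3, MeOH, 0 °C
Reagents that add atoms: none
Why: Sakurai-type amidoalkylation: after in-flask O-silylation (21), TMSOTf ionises 20 to the N-acyliminium ion 22, which is attacked by the terminal CH2 of the allylsilane (the future C13); the resulting C12 cation is β to silicon and loses Me3Si at once, which creates the C12=C12′ methylene and the C13–C14 bond regiospecifically (SE2′). The allylsilane is the most nucleophilic π-system by a wide margin, the hindered pyridine removes triflic acid that would otherwise protodesilylate it, and neither C8 nor the C10=C11 geometry takes part. Methanolysis of the O–Si bond of 23 releases the target.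

## Compound list

1 | pent-1-en-4-yne | C=CCC#C | starting material
2 | 2-[(1E)-penta-1,4-dien-1-yl]-4,4,5,5-tetramethyl-1,3,2-dioxaborolane | C=CC/C=C/B1OC(C)(C)C(C)(C)O1 | intermediate
3 | ethyl 2-cyano-2-methylpropanoate | CCOC(=O)C(C)(C)C#N | starting material
4 | ethyl 3-amino-2,2-dimethyl-3-sulfanylidenepropanoate | CCOC(=O)C(C)(C)C(N)=S | intermediate
5 | 1,3-dichloropropan-2-one | O=C(CCl)CCl | starting material
6 | ethyl 2-[4-(chloromethyl)-1,3-thiazol-2-yl]-2-methylpropanoate | CCOC(=O)C(C)(C)c1nc(CCl)cs1 | intermediate
7 | ethyl 2-{4-[(2E)-hexa-2,5-dien-1-yl]-1,3-thiazol-2-yl}-2-methylpropanoate | CCOC(=O)C(C)(C)c1nc(C/C=C/CC=C)cs1 | intermediate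
8 | diisobutylaluminium ethyl hemiacetal of 9 (aluminium hemiacetal) | CCOC(O[Al](CC(C)C)CC(C)C)C(C)(C)c1nc(C/C=C/CC=C)cs1 | intermediate
9 | 2-{4-[(2E)-hexa-2,5-dien-1-yl]-1,3-thiazol-2-yl}-2-methylpropanal | O=CC(C)(C)c1nc(C/C=C/CC=C)cs1 | intermediate
10 | 4,4,5,5-tetramethyl-2-(propa-1,2-dien-1-yl)-1,3,2-dioxaborolane | C=C=CB1OC(C)(C)C(C)(C)O1 | starting material
11 | O-pinacolboryl ether of 12 | CC(C)(c1nc(C/C=C/CC=C)cs1)[C@H](OB1OC(C)(C)C(C)(C)O1)CC#C | intermediate
12 | (3R)-2-{4-[(2E)-hexa-2,5-dien-1-yl]-1,3-thiazol-2-yl}-2-methylhex-5-yn-3-ol | CC(C)(c1nc(C/C=C/CC=C)cs1)[C@H](O)CC#C | intermediate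
13 | (2R)-2-(2-{4-[(2E)-hexa-2,5-dien-1-yl]-1,3-thiazol-2-yl}propan-2-yl)-2,3-dihydrofuran | CC(C)(c1nc(C/C=C/CC=C)cs1)[C@H]1CC=CO1 | intermediate
14 | (2-bromoprop-2-en-1-yl)trimethylsilane | C=C(Br)C[Si](C)(C)C | starting material
15 | [3-(trimethylsilyl)prop-1-en-2-yl]magnesium bromide | C=C([Mg]Br)C[Si](C)(C)C | intermediate
16 | bromomagnesium alkoxide of 17 | CC(C)(c1nc(C/C=C/CC=C)cs1)[C@H](O[Mg]Br)C/C=C\C(=C)C[Si](C)(C)C | intermediate
17 | (3R,5Z)-2-{4-[(2E)-hexa-2,5-dien-1-yl]-1,3-thiazol-2-yl}-2-methyl-7-[(trimethylsilyl)methyl]octa-5,7-dien-3-ol | CC(C)(c1nc(C/C=C/CC=C)cs1)[C@H](O)C/C=C\C(=C)C[Si](C)(C)C | intermediate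
18 | methyl carbamate | COC(N)=O | starting material
19 | methyl N-(hydroxymethyl)carbamate | COC(=O)NCO | intermediate
20 | methyl N-(methoxymethyl)carbamate | COCNC(=O)OC | intermediate
21 | O-trimethylsilyl ether of 17 | CC(C)(c1nc(C/C=C/CC=C)cs1)[C@H](O[Si](C)(C)C)C/C=C\C(=C)C[Si](C)(C)C | intermediate
22 | N-(methoxycarbonyl)methaniminium trifluoromethanesulfonate | C=[NH+]C(=O)OC.[O-]S(=O)(=O)C(F)(F)F | intermediate
23 | O-trimethylsilyl ether of the target | C=CC/C=C/Cc1csc(C(C)(C)[C@H](O[Si](C)(C)C)C/C=C\C(=C)CCNC(=O)OC)n1 | intermediate
24 | methyl N-[(4Z,7R)-8-{4-[(2E)-hexa-2,5-dien-1-yl]-1,3-thiazol-2-yl}-7-hydroxy-8-methyl-3-methylidenenon-4-en-1-yl]carbamate | C=CC/C=C/Cc1csc(C(C)(C)[C@H](O)C/C=C\C(=C)CCNC(=O)OC)n1 | target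

## Step count and least certain steps

Total step count: 10. Longest linear sequence: 8 steps (3 → 4 → 6 → 7 → 9 → 12 → 13 → 17 → 24; steps 2, 3, 4, 5, 6, 7, 8 and 10). Steps 1 and 9 are side branches.

Step 8 (key step). The reaction type is established for aryl, methyl and silylmethyl Grignard reagents; a branched alkenyl Grignard reagent is an extension within that type. Most likely to go wrong:
- oxidative addition of electron-rich Ni(0) into a thiazole C–S bond in competition with the vinylic C–O bond;
- slow transmetalation of the hindered alkenyl nucleophile, with homocoupling as the outlet;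
- nickel-hydride-mediated migration of the skipped diene or Z-to-E isomerisation of the new diene if the reaction has to be heated.

Fallback, which gives up the ring template for a triple-bond template: set out from 12. A Sonogashira coupling of 12 with 14 (Pd(PPh3)4, CuI, iPr2NH) gives the enyne allylsilane (3R)-2-{4-[(2E)-hexa-2,5-dien-1-yl]-1,3-thiazol-2-yl}-2-methyl-7-[(trimethylsilyl)methyl]oct-7-en-5-yn-3-ol F1. Cis-semireduction of its conjugated triple bond with Zn(Cu/Ag) in aqueous methanol, which leaves isolated alkenes and sulfur heterocycles alone, comes back to the route at 17.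

Step 10. Most likely to go wrong:
- protodesilylation of the allylsilane by adventitious triflic acid, which would leave a 2-methyl diene;
- capture of the allyl-type cation by the carbamate oxygen (ring closure to an oxazinone) or bond rotation in that cation before silicon is lost, with erosion of the Z geometry;
- a second amidoalkylation of the product diene if the electrophile is in excess.

Fallback, which brings the carbamate in before the diene exists: set out from 12, 14 and 20. Amidoalkylation of the simple allylsilane 14 with 20 (TMSOTf, CH2Cl2, −78 °C) gives methyl N-(3-bromobut-3-en-1-yl)carbamate F2. Sonogashira coupling of F2 with 12 gives the enyne carbamate methyl N-[(7R)-8-{4-[(2E)-hexa-2,5-dien-1-yl]-1,3-thiazol-2-yl}-7-hydroxy-8-methyl-3-methylidenenon-4-yn-1-yl]carbamate F3. Zn(Cu/Ag) semireduction of F3 comes back to the route at 24.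

Step 7. Most likely to go wrong:
- sequestration of the molybdenum carbonyl fragment by the thiazole, so that the vinylidene pathway stalls;
- metal-mediated migration of the skipped diene;
- hydrolysis or alcohol addition at the enol ether during isolation.

Fallback, which builds the enol ether by elimination instead of cycloisomerisation: set out from 12. Ruthenium-catalysed anti-Markovnikov hydration of the terminal alkyne (CpRu/bipyridyl-type catalyst, aqueous acetone) gives the γ-hydroxy aldehyde, which closes to the lactol (5R)-5-(2-{4-[(2E)-hexa-2,5-dien-1-yl]-1,3-thiazol-2-yl}propan-2-yl)oxolan-2-ol F4. Mesylation and elimination (MsCl, Et3N, CH2Cl2, −20 °C to reflux) comes back to the route at 13.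

Step 6. Most likely to go wrong:
- insufficient facial selectivity with a hindered α-quaternary aliphatic aldehyde;
- partial neutralisation of the phosphoric acid by the thiazole nitrogen, or chelation of boron between the carbonyl oxygen and that nitrogen, which would open an uncatalysed racemic pathway.

Fallback, which sets C8 by resolution of an epoxide instead of by face-selective addition: set out from 9. Corey–Chaykovsky methylenation (Me3S+ I−, KOtBu, THF/DMSO, 0 °C) gives the racemic epoxide 4-[(2E)-hexa-2,5-dien-1-yl]-2-[2-(oxiran-2-yl)propan-2-yl]-1,3-thiazole F5. Hydrolytic kinetic resolution with the (salen)Co(III) acetate antipode that consumes the (R)-epoxide leaves the (S)-epoxide F6. Opening of F6 at its CH2 terminus with lithium (trimethylsilyl)acetylide and BF3·OEt2 (THF, −78 °C) gives the silyl alkynol (3R)-2-{4-[(2E)-hexa-2,5-dien-1-yl]-1,3-thiazol-2-yl}-2-methyl-6-(trimethylsilyl)hex-5-yn-3-ol F7. Desilylation with K2CO3 in MeOH comes back to the route at 12.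

## Further compounds

F1 | step 8 | (3R)-2-{4-[(2E)-hexa-2,5-dien-1-yl]-1,3-thiazol-2-yl}-2-methyl-7-[(trimethylsilyl)methyl]oct-7-en-5-yn-3-ol | CC(C)(c1nc(C/C=C/CC=C)cs1)[C@H](O)CC#CC(=C)C[Si](C)(C)C
F2 | step 10 | methyl N-(3-bromobut-3-en-1-yl)carbamate | C=C(Br)CCNC(=O)OC
F3 | step 10 | methyl N-[(7R)-8-{4-[(2E)-hexa-2,5-dien-1-yl]-1,3-thiazol-2-yl}-7-hydroxy-8-methyl-3-methylidenenon-4-yn-1-yl]carbamate | C=CC/C=C/Cc1csc(C(C)(C)[C@H](O)CC#CC(=C)CCNC(=O)OC)n1
F4 | step 7 | (5R)-5-(2-{4-[(2E)-hexa-2,5-dien-1-yl]-1,3-thiazol-2-yl}propan-2-yl)oxolan-2-ol (anomer mixture) | CC(C)(c1nc(C/C=C/CC=C)cs1)[C@H]1CCC(O)O1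
F5 | step 6 | 4-[(2E)-hexa-2,5-dien-1-yl]-2-[2-(oxiran-2-yl)propan-2-yl]-1,3-thiazole (racemic) | CC(C)(c1nc(C/C=C/CC=C)cs1)C1CO1
F6 | step 6 | 4-[(2E)-hexa-2,5-dien-1-yl]-2-{2-[(2S)-oxiran-2-yl]propan-2-yl}-1,3-thiazole | CC(C)(c1nc(C/C=C/CC=C)cs1)[C@H]1CO1
F7 | step 6 | (3R)-2-{4-[(2E)-hexa-2,5-dien-1-yl]-1,3-thiazol-2-yl}-2-methyl-6-(trimethylsilyl)hex-5-yn-3-ol | CC(C)(c1nc(C/C=C/CC=C)cs1)[C@H](O)CC#C[Si](C)(C)C
A1 | alternative 1 | 2-{(3R,5Z)-3-[(tert-butyldimethylsilyl)oxy]-6-iodo-2-methylhex-5-en-2-yl}-4-[(2E)-hexa-2,5-dien-1-yl]-1,3-thiazole | CC(C)(c1nc(C/C=C/CC=C)cs1)[C@H](O[Si](C)(C)C(C)(C)C)C/C=C\I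
A2 | alternative 1 | methyl N-[3-(tributylstannyl)but-3-en-1-yl]carbamate | CCCC[Sn](CCCC)(CCCC)C(=C)CCNC(=O)OC
A3 | alternative 2 | (3R)-2-{4-[(2E)-hexa-2,5-dien-1-yl]-1,3-thiazol-2-yl}-2-methylhex-5-en-3-ol | CC(C)(c1nc(C/C=C/CC=C)cs1)[C@H](O)CC=C
A4 | alternative 2 | methyl N-(but-3-yn-1-yl)carbamate | C#CCCNC(=O)OC
A5 | alternative 2 | (7Z,10R)-10-(2-{4-[(2E)-hexa-2,5-dien-1-yl]-1,3-thiazol-2-yl}propan-2-yl)-6-methylidene-1-oxa-3-azacyclodec-7-en-2-one | O=C1NCCC(=C)/C=C\C[C@H](C(C)(C)c2nc(C/C=C/CC=C)cs2)O1
A6 | alternative 3 | {(3R)-3-[(tert-butyldimethylsilyl)oxy]-4-{4-[(2E)-hexa-2,5-dien-1-yl]-1,3-thiazol-2-yl}-4-methylpentyl}triphenylphosphonium iodide | CC(C)(c1nc(C/C=C/CC=C)cs1)[C@H](O[Si](C)(C)C(C)(C)C)CC[P+](c1ccccc1)(c1ccccc1)c1ccccc1.[I-]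
A7 | alternative 3 | methyl N-(3-formylbut-3-en-1-yl)carbamate | C=C(C=O)CCNC(=O)OC
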